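**Plan**
- Structural feature: C9, C10=C11 and the oxygen-bearing quaternary C12 of the cyclopentenone correspond to the carbinol-bearing α-carbon, the two β-carbons and the alkylated α-carbon of a 2,5-disubstituted furan, whose ring oxygen becomes the C9 carbonyl. A furyl carbinol at C8 therefore lacks only the ring bond C8–C12.
- Retrosynthetic cuts, in order: C12 O–acetyl; C5=C6 (Wittig); C7=C8 (E1cB opening of a C6/C7 dioxolane); C10–Cl (epoxide, then HCl); ring bond C8–C12 (Piancatelli rearrangement); C8–C9 (furyllithium plus aldehyde); C12–C13 (furan alkylation).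
- Forward order: furan is alkylated with the Z-octenyl bromide, lithiated and added to (R)-glyceraldehyde acetonide. The rearrangement then builds the only ring, and chlorine, the exocyclic alkene, the aldehyde, the α-chain and the acetate follow.
- Stereochemistry: C12 comes from the sense of the conrotatory closure, steered by the chiral-pool centre C7 and secured by separation of diastereomers. 14Z comes from (Z)-oct-2-en-1-ol, 7E from the elimination and 5Z from the non-stabilised ylide.

Key step: step 4

Remark: atoms carry prostanoid numbers (C1 ester carbon; C8–C12 ring with C9 carbonyl, C10 chlorine, C12 acetate; C13–C20 octenyl chain). Aldehyde 6 is assumed to be used freshly distilled, and carbinol 8 as its mixture of C8 epimers.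

**Route**

Step 1
Reactants: 1 (Z)-oct-2-en-1-ol
Product: 2 (Z)-1-bromooct-2-ene
Conditions: CBr4, PPh3, CH2Cl2, 0 °C
Reagents that add atoms: carbon tetrabromide, BrC(Br)(Br)Br
Why: Appel reaction; bromide displaces the alkoxyphosphonium group by SN2 at the primary carbon, so the Z alkene is kept and no allylic transposition is expected at 0 °C.

Step 2
Reactants: 3 furan; 2 (Z)-1-bromooct-2-ene
Product: 5 2-[(2Z)-oct-2-en-1-yl]furan, via 2-furyllithium 4 (not isolated)
Conditions: n-BuLi, THF, −78 → 0 °C; then 2, −78 → 23 °C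
Reagents that add atoms: none
Why: α-Lithiation of furan followed by SN2 alkylation at the unhindered primary allylic carbon, which leaves the Z geometry untouched.

Step 3
Reactants: 5 2-[(2Z)-oct-2-en-1-yl]furan; 6 (R)-2,2-dimethyl-1,3-dioxolane-4-carbaldehyde
Product: 8 (R)-[(4R)-2,2-dimethyl-1,3-dioxolan-4-yl]{5-[(2Z)-oct-2-en-1-yl]furan-2-yl}methanol (anti epimer shown; the C8 epimer accompanies it), via 5-lithio-2-octenylfuran 7 (not isolated)
Conditions: n-BuLi, THF, −20 → 0 °C; then 6, −78 °C; H2O
Reagents that add atoms: none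
Why: Kinetic lithiation of the free furan α-position (faster than deprotonation of the furyl-allyl CH2, as with difurylmethanes) and 1,2-addition to the aldehyde; a Felkin-type preference for the anti epimer is expected but immaterial, because C8 becomes planar on ionisation in step 4.

Step 4
Reactants: 8 (R)-[(4R)-2,2-dimethyl-1,3-dioxolan-4-yl]{5-[(2Z)-oct-2-en-1-yl]furan-2-yl}methanol
Product: 10 (4R,5S)-5-[(4S)-2,2-dimethyl-1,3-dioxolan-4-yl]-4-hydroxy-4-[(2Z)-oct-2-en-1-yl]cyclopent-2-en-1-one, via hydroxypentadienyl cation 9 (not isolated)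
Conditions: ZnCl2 (2 equiv), acetone/H2O (2:1), 60 °C; SiO2 chromatography to remove the 12S trans diastereomer
Reagents that add atoms: water, O
Why: Proposed new method: Zn-assisted ionisation of either C8 epimer gives one furan-stabilised cation, water adds at the alkylated α-carbon C12, the hemiketal opens to the 1,4-dihydroxypentadienyl cation 9, and thermal conrotatory 4π closure joins C8 to C12 before proton loss from the C9 oxygen releases the enone. The closest known reaction is the ZnCl2-mediated Piancatelli rearrangement of 5-alkyl-2-furylcarbinols to trans-4-alkyl-4-hydroxy-5-substituted cyclopentenones, which is established only without control of absolute configuration; the new element is the relay of configuration from C7 to C12. The five-membered carbocycle, the only ring of the target, closes by this conrotatory electrocyclisation of the U-shaped cation (Nazarov-type closure). C8 and C12 are set together: their trans relation follows from conrotation of a cation that carries the C7 substituent and the C12 hydroxyl on its outer positions, and the absolute sense is expected to come from C7, whose hydrogen should lie in the cation plane to avoid allylic strain with the C9 hydroxyl so that C12 bonds to the face of C8 anti to the C7–O bond, giving 12R from the (R)-aldehyde. The step needs this torquoselectivity, reaction at the furan without harm to the Z alkene, and survival of the ketal; the homochiral dioxolane supplies the first and in any case makes the two trans products separable diastereomers, the non-oxidising Lewis acid the second, and acetone as cosolvent in a weakly acidic medium the third.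

Step 5
Reactants: 10 (4R,5S)-5-[(4S)-2,2-dimethyl-1,3-dioxolan-4-yl]-4-hydroxy-4-[(2Z)-oct-2-en-1-yl]cyclopent-2-en-1-one
Product: 11 3-[(4S)-2,2-dimethyl-1,3-dioxolan-4-yl]-4-hydroxy-4-[(2Z)-oct-2-en-1-yl]-6-oxabicyclo[3.1.0]hexan-2-one (10,11-epoxide of 10; oxirane cis to the C12 hydroxyl)
Conditions: 30% aq. H2O2, NaOH (0.2 equiv), MeOH, −20 → 0 °C
Reagents that add atoms: hydrogen peroxide, OO
Why: Weitz–Scheffer epoxidation; hydroperoxide adds in conjugate fashion only to the electron-poor C10=C11 bond (the isolated Z alkene is inert), expectedly on the face of the C12 hydroxyl away from both side chains, while low temperature and substoichiometric base keep enolisation at C8 (E1cB loss of the C7 oxygen, retro-aldol) from competing; the oxirane configuration is erased in step 6.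

Step 6
Reactants: 11 10,11-epoxide of 10
Product: 13 (4S,5S)-2-chloro-5-[(4S)-2,2-dimethyl-1,3-dioxolan-4-yl]-4-hydroxy-4-[(2Z)-oct-2-en-1-yl]cyclopent-2-en-1-one (C8 and C12 spatially as in 10), via trans-chlorohydrin 12 (not isolated)
Conditions: 37% aq. HCl (3 equiv), acetone, 0 → 23 °C
Reagents that add atoms: hydrogen chloride, Cl
Why: Acid-promoted opening of the α,β-epoxy ketone by chloride at C10 (SN2 at the α-carbon, not at neopentyl C11) gives chlorohydrin 12, which dehydrates to the 2-chloro enone, the classical epoxy ketone to α-halo enone conversion; acetone as solvent holds the isopropylidene ketal in place, and the C12 alcohol does not ionise next to the electron-poor ring.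

Step 7
Reactants: 13 (4S,5S)-2-chloro-5-[(4S)-2,2-dimethyl-1,3-dioxolan-4-yl]-4-hydroxy-4-[(2Z)-oct-2-en-1-yl]cyclopent-2-en-1-one
Product: 14 (4R,5E)-2-chloro-4-hydroxy-5-(2-hydroxyethylidene)-4-[(2Z)-oct-2-en-1-yl]cyclopent-2-en-1-one
Conditions: DBU (1.5 equiv), CH2Cl2, 0 → 23 °C
Reagents that add atoms: none
Why: E1cB elimination; DBU removes the only enolisable proton (C8–H), the cross-conjugated enolate expels the C7 oxygen of the dioxolane and the hemiketal alkoxide loses acetone to leave the C6 alcohol, whereas elimination toward C12 would give a cyclopentadienone and is not expected; the 7E geometry, in which C6 avoids the C9 carbonyl oxygen, should predominate (any 7Z isomer is removed here or equilibrates at the aldehyde stage), and C12 is untouched.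

Step 8
Reactants: 14 (4R,5E)-2-chloro-4-hydroxy-5-(2-hydroxyethylidene)-4-[(2Z)-oct-2-en-1-yl]cyclopent-2-en-1-one
Product: 15 (2E)-2-{(5R)-3-chloro-5-hydroxy-5-[(2Z)-oct-2-en-1-yl]-2-oxocyclopent-3-en-1-ylidene}acetaldehyde
Conditions: Dess–Martin periodinane (1.1 equiv), NaHCO3, CH2Cl2, 0 °C
Reagents that add atoms: none
Why: Dess–Martin oxidation of the primary allylic alcohol under buffered, non-basic conditions; the tertiary C12 alcohol cannot be oxidised, a single equivalent of oxidant avoids further oxidation of any lactol form, and the E enal with the two carbonyl-bearing carbons trans is the thermodynamically preferred geometry.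

Step 9
Reactants: 16 methyl 5-bromopentanoate
Product: 17 (5-methoxy-5-oxopentyl)triphenylphosphonium bromide
Conditions: PPh3, MeCN, 82 °C
Reagents that add atoms: triphenylphosphine, c1ccc(cc1)P(c1ccccc1)c1ccccc1
Why: SN2 quaternisation of the phosphine by the primary bromide; the ester is inert.

Step 10
Reactants: 15 (2E)-2-{(5R)-3-chloro-5-hydroxy-5-[(2Z)-oct-2-en-1-yl]-2-oxocyclopent-3-en-1-ylidene}acetaldehyde; 17 (5-methoxy-5-oxopentyl)triphenylphosphonium bromide
Product: 19 methyl (5Z,7E)-7-{(5R)-3-chloro-5-hydroxy-5-[(2Z)-oct-2-en-1-yl]-2-oxocyclopent-3-en-1-ylidene}hept-5-enoate, via phosphorus ylide 18 (not isolated)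
Conditions: 17 (2.3 equiv), NaN(SiMe3)2 (2.2 equiv), THF, −78 °C; then 15, −78 → −20 °C
Reagents that add atoms: none
Why: Wittig olefination with a non-stabilised ylide under lithium-free conditions at low temperature gives the 5Z alkene through the kinetically favoured cis-oxaphosphetane; the aldehyde reacts far faster than the hindered cross-conjugated ketone or the esters, and the extra equivalent of ylide only deprotonates the C12 hydroxyl.

Step 11
Reactants: 19 methyl (5Z,7E)-7-{(5R)-3-chloro-5-hydroxy-5-[(2Z)-oct-2-en-1-yl]-2-oxocyclopent-3-en-1-ylidene}hept-5-enoate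
Product: 20 methyl (5Z,7E)-7-{(5R)-5-acetoxy-3-chloro-5-[(2Z)-oct-2-en-1-yl]-2-oxocyclopent-3-en-1-ylidene}hept-5-enoate
Conditions: Ac2O, DMAP, Et3N, CH2Cl2, 23 °C
Reagents that add atoms: acetic anhydride, CC(=O)OC(C)=O
Why: DMAP-catalysed acylation of the tertiary alcohol; with C8 now sp2 there is no enolisable hydrogen from which the new acetate could be eliminated, and no stereocentre is touched.

**Compound list**

1 | (Z)-oct-2-en-1-ol | CCCCC/C=C\CO | starting material
2 | (Z)-1-bromooct-2-ene | CCCCC/C=C\CBr | intermediate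
3 | furan | c1ccoc1 | starting material
4 | 2-furyllithium (formed in the flask) | [Li]c1ccco1 | intermediate
5 | 2-[(2Z)-oct-2-en-1-yl]furan | CCCCC/C=C\Cc1ccco1 | intermediate
6 | (R)-2,2-dimethyl-1,3-dioxolane-4-carbaldehyde | O=C[C@H]1COC(C)(C)O1 | starting material
7 | {5-[(2Z)-oct-2-en-1-yl]furan-2-yl}lithium (formed in the flask) | CCCCC/C=C\Cc1ccc([Li])o1 | intermediate
8 | (R)-[(4R)-2,2-dimethyl-1,3-dioxolan-4-yl]{5-[(2Z)-oct-2-en-1-yl]furan-2-yl}methanol (anti epimer shown; C8 epimer also present) | CCCCC/C=C\Cc1ccc(o1)[C@H](O)[C@H]2COC(C)(C)O2 | intermediate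
9 | 1,4-dihydroxypentadienyl cation spanning C8 to C12 (drawn as the C12 oxocarbenium form; formed in the flask) | CCCCC/C=C\CC(=[OH+])/C=C\C(O)=C\[C@H]1COC(C)(C)O1 | intermediate
10 | (4R,5S)-5-[(4S)-2,2-dimethyl-1,3-dioxolan-4-yl]-4-hydroxy-4-[(2Z)-oct-2-en-1-yl]cyclopent-2-en-1-one | CCCCC/C=C\C[C@@]1(O)C=CC(=O)[C@H]1[C@H]2COC(C)(C)O2 | intermediate
11 | 3-[(4S)-2,2-dimethyl-1,3-dioxolan-4-yl]-4-hydroxy-4-[(2Z)-oct-2-en-1-yl]-6-oxabicyclo[3.1.0]hexan-2-one (10,11-epoxide of 10, oxirane cis to the C12 hydroxyl) | CCCCC/C=C\C[C@@]1(O)[C@@H]2O[C@@H]2C(=O)[C@H]1[C@H]3COC(C)(C)O3 | intermediate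
12 | 2-chloro-5-[(4S)-2,2-dimethyl-1,3-dioxolan-4-yl]-3,4-dihydroxy-4-[(2Z)-oct-2-en-1-yl]cyclopentan-1-one (chlorine trans to the C11 hydroxyl, C11 and C12 hydroxyls cis; formed in the flask) | CCCCC/C=C\C[C@@]1(O)[C@H](O)[C@@H](Cl)C(=O)[C@H]1[C@H]2COC(C)(C)O2 | intermediate
13 | (4S,5S)-2-chloro-5-[(4S)-2,2-dimethyl-1,3-dioxolan-4-yl]-4-hydroxy-4-[(2Z)-oct-2-en-1-yl]cyclopent-2-en-1-one | CCCCC/C=C\C[C@@]1(O)C=C(Cl)C(=O)[C@H]1[C@H]2COC(C)(C)O2 | intermediate
14 | (4R,5E)-2-chloro-4-hydroxy-5-(2-hydroxyethylidene)-4-[(2Z)-oct-2-en-1-yl]cyclopent-2-en-1-one | CCCCC/C=C\C[C@@]1(O)C=C(Cl)C(=O)/C1=C/CO | intermediate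
15 | (2E)-2-{(5R)-3-chloro-5-hydroxy-5-[(2Z)-oct-2-en-1-yl]-2-oxocyclopent-3-en-1-ylidene}acetaldehyde | CCCCC/C=C\C[C@@]1(O)C=C(Cl)C(=O)/C1=C/C=O | intermediate
16 | methyl 5-bromopentanoate | COC(=O)CCCCBr | starting material
17 | (5-methoxy-5-oxopentyl)triphenylphosphonium bromide | COC(=O)CCCC[P+](c1ccccc1)(c1ccccc1)c1ccccc1.[Br-] | intermediate
18 | methyl 5-(triphenyl-λ5-phosphanylidene)pentanoate (ylide, formed in the flask) | COC(=O)CCCC=P(c1ccccc1)(c1ccccc1)c1ccccc1 | intermediate
19 | methyl (5Z,7E)-7-{(5R)-3-chloro-5-hydroxy-5-[(2Z)-oct-2-en-1-yl]-2-oxocyclopent-3-en-1-ylidene}hept-5-enoate | CCCCC/C=C\C[C@@]1(O)C=C(Cl)C(=O)/C1=C/C=C\CCCC(=O)OC | intermediate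
20 | methyl (5Z,7E)-7-{(5R)-5-acetoxy-3-chloro-5-[(2Z)-oct-2-en-1-yl]-2-oxocyclopent-3-en-1-ylidene}hept-5-enoate | CCCCC/C=C\C[C@@]1(OC(C)=O)C=C(Cl)C(=O)/C1=C/C=C\CCCC(=O)OC | target

**Step count**
Total: 11 steps. Longest linear sequence: 10 steps (steps 1–8, 10, 11, from (Z)-oct-2-en-1-ol).

**Steps most likely to fail**

Step 4 (the proposed new method). The two senses of conrotation may be poorly differentiated, or the sense that leads to 12S may be preferred, so that the needed diastereomer is the minor product (poor torquoselectivity).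
- Fallback, known chemistry only: the C12 configuration is obtained by resolution instead of induction, with the mirror-image chiral-pool centre as a covalently bound resolving group. It asks nothing of the rearrangement beyond its established trans-selective course and relies on chromatographic separation of diastereomers.
- It sets out from 5 and comes back at 14.
- Lithio furan 7, made from 5 as in step 3, is added to commercial (S)-2,2-dimethyl-1,3-dioxolane-4-carbaldehyde to give the enantiomeric carbinol F1. The ZnCl2 rearrangement passes through the mirror-image cation F2, and the 12R trans diastereomer, the C7 epimer of 10 F3, is separated on silica from its 12S partner, which in this series is the isomer disfavoured by whatever facial bias the first series showed. Epoxidation as in step 5 gives oxirane F4, HCl in acetone gives, through chlorohydrin F5, the chloro enone F6, and DBU opens the dioxolane of F6 to give 14, where C7 and C8 are no longer stereocentres.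

Step 10. Conjugate addition of the basic ylide to the chloro dienone, or base-induced decomposition of the doubly activated enal, may outrun olefination, and the 5Z selectivity may erode.
- Fallback: the alkene geometry and the chain are delivered separately, without a basic ylide. It sets out from 15 and comes back at 19.
- Dibromo-olefination of 15 (CBr4, PPh3, Zn dust, CH2Cl2, 0 °C) gives the 1,1-dibromodiene F7. Palladium-catalysed hydrogenolysis of the bromine trans to C7 (Pd(PPh3)4, Bu3SnH, toluene, 23 °C) leaves the Z bromodiene F8. Negishi coupling of F8 with (4-methoxy-4-oxobutyl)zinc iodide F9, prepared from methyl 4-iodobutanoate and Zn dust in THF, under Pd(PPh3)4 catalysis forms C4–C5 with retention of geometry and gives 19.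

Step 6. Partial hydrolysis or migration of the isopropylidene ketal, and ketal formation at the cis C11/C12 diol of 12, may give mixtures and stall the dehydration.
- Fallback: the ketal is given up on purpose and the C7 oxygen is turned into a better leaving group. It sets out from 11 and comes back at 14.
- Aqueous HCl in THF without acetone takes 11 through 12 and 13 to the chloro enone triol F10. 1,1′-Carbonyldiimidazole in CH2Cl2 closes the C6/C7 diol to the cyclic carbonate F11 (the tertiary C12 hydroxyl does not react), and DBU then triggers E1cB opening of the carbonate with loss of carbon dioxide to give 14.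

**Further compounds**

F1 | step 4 | (S)-[(4S)-2,2-dimethyl-1,3-dioxolan-4-yl]{5-[(2Z)-oct-2-en-1-yl]furan-2-yl}methanol (enantiomer of 8) | CCCCC/C=C\Cc1ccc(o1)[C@@H](O)[C@@H]2COC(C)(C)O2
F2 | step 4 | mirror-image 1,4-dihydroxypentadienyl cation (enantiomer of 9) | CCCCC/C=C\CC(=[OH+])/C=C\C(O)=C\[C@@H]1COC(C)(C)O1
F3 | step 4 | (4R,5S)-5-[(4R)-2,2-dimethyl-1,3-dioxolan-4-yl]-4-hydroxy-4-[(2Z)-oct-2-en-1-yl]cyclopent-2-en-1-one (C7 epimer of 10) | CCCCC/C=C\C[C@@]1(O)C=CC(=O)[C@H]1[C@@H]2COC(C)(C)O2
F4 | step 4 | 10,11-epoxide of F3, oxirane cis to the C12 hydroxyl (C7 epimer of 11) | CCCCC/C=C\C[C@@]1(O)[C@@H]2O[C@@H]2C(=O)[C@H]1[C@@H]3COC(C)(C)O3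
F5 | step 4 | trans-chlorohydrin from F4 (C7 epimer of 12) | CCCCC/C=C\C[C@@]1(O)[C@H](O)[C@@H](Cl)C(=O)[C@H]1[C@@H]2COC(C)(C)O2
F6 | step 4 | (4S,5S)-2-chloro-5-[(4R)-2,2-dimethyl-1,3-dioxolan-4-yl]-4-hydroxy-4-[(2Z)-oct-2-en-1-yl]cyclopent-2-en-1-one (C7 epimer of 13) | CCCCC/C=C\C[C@@]1(O)C=C(Cl)C(=O)[C@H]1[C@@H]2COC(C)(C)O2
F7 | step 10 | (4R,5E)-2-chloro-5-(3,3-dibromoprop-2-en-1-ylidene)-4-hydroxy-4-[(2Z)-oct-2-en-1-yl]cyclopent-2-en-1-one | CCCCC/C=C\C[C@@]1(O)C=C(Cl)C(=O)/C1=C/C=C(Br)Br
F8 | step 10 | (4R,5E)-5-[(2Z)-3-bromoprop-2-en-1-ylidene]-2-chloro-4-hydroxy-4-[(2Z)-oct-2-en-1-yl]cyclopent-2-en-1-one | CCCCC/C=C\C[C@@]1(O)C=C(Cl)C(=O)/C1=C/C=C\Br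
F9 | step 10 | (4-methoxy-4-oxobutyl)zinc iodide | COC(=O)CCC[Zn]I
F10 | step 6 | (4S,5S)-2-chloro-5-[(1S)-1,2-dihydroxyethyl]-4-hydroxy-4-[(2Z)-oct-2-en-1-yl]cyclopent-2-en-1-one | CCCCC/C=C\C[C@@]1(O)C=C(Cl)C(=O)[C@H]1[C@H](O)CO
F11 | step 6 | (4S)-4-{(1S,5S)-3-chloro-5-hydroxy-5-[(2Z)-oct-2-en-1-yl]-2-oxocyclopent-3-en-1-yl}-1,3-dioxolan-2-one (configuration as in 13) | CCCCC/C=C\C[C@@]1(O)C=C(Cl)C(=O)[C@H]1[C@H]2COC(=O)O2
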